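**Retrosynthetic overview**
1. The C8 methacrylate and C11 acetate are put on last. The 8,11-diol comes from chelation-controlled reduction of an 11-hydroxy-8-ketone.
2. Ring A (cyclopentenone, C1–C5) is cut at C1–C2 and C4–C5. The C2–C3(=O)–C4(C15) unit is delivered as chloro keto ylide 13 to a cycloheptenone (C5=O, C1=C10) in one reductive (3+2) annulation.
3. Enabling feature: ring A shares only the C1–C5 bond with ring B, C5 is an sp2 carbon at ketone level, and C1 is its α-carbon next to the methyl-bearing C10. Hydride addition at C10 of the enone C5(=O)–C1=C10(C14) therefore sets C10 and gives a regiodefined C1 nucleophile beside the C5 electrophile.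
4. Ring B (seven-membered) comes from one-carbon ring expansion of a cyclohexanone (cyclopropanation of a position-defined silyl enol ether, then FeCl3). C7 is set by rhodium-catalysed asymmetric 1,4-addition to a purchased enone ketal.
5. Order of rings: six-membered carbocycle (purchased) → ring B (step 7) → ring A (step 9).

Key step: step 9

Remark: guaiane numbering is used for the bicyclic compounds (C1 ring-fusion CH, C2 CH2, C3 C=O, C4 C(CH3)=, C5 ring-fusion sp2 C, C6 CH2, C7 CH, C8 CH–O, C9 CH2, C10 CH(CH3), C11 C(CH3)2–O). The hands of the two chiral ligands (steps 2 and 9) are assigned from the usual enantioface models for cyclic enones and would be confirmed on model enones.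

**Step 1**
Reactants: 1 1,4-dioxaspiro[4.5]dec-6-en-8-one
Product: 2 (±)-9-methyl-1,4-dioxaspiro[4.5]dec-6-en-8-one
Conditions: LDA, THF, −78 °C; MeI, −78 → 0 °C
Reagents that add atoms: iodomethane, CI
Why: Kinetic deprotonation of the enone can occur only at the sp3 α′-carbon C9 and the lithium enolate is C-methylated (α′-alkylation of a cyclohexenone), the new centre being left racemic because it becomes sp2 in step 5.

**Step 2**
Reactants: 2 (±)-9-methyl-1,4-dioxaspiro[4.5]dec-6-en-8-one
Product: 3 (6R)-9-methyl-6-(prop-1-en-2-yl)-1,4-dioxaspiro[4.5]decan-8-one (C9 epimer mixture)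
Conditions: [RhCl(C2H4)2]2 (2.5 mol %), (R)-BINAP, isopropenylboronic acid pinacol ester, KOH (aq), 1,4-dioxane, 60 °C
Reagents that add atoms: isopropenylboronic acid pinacol ester, CC(=C)B1OC(C)(C)C(C)(C)O1
Why: Hayashi–Miyaura rhodium-catalysed asymmetric 1,4-addition of an alkenylboron reagent to a cyclic enone, in which the BINAP-bound alkenylrhodium adds to the Si face of C6 and so sets the future C7 as (6R), while C9 stays an inconsequential epimer mixture.

**Step 3**
Reactants: 3 (6R)-9-methyl-6-(prop-1-en-2-yl)-1,4-dioxaspiro[4.5]decan-8-one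
Product: 4 (6R)-6-(2-hydroxypropan-2-yl)-9-methyl-1,4-dioxaspiro[4.5]decan-8-one (C9 epimer mixture)
Conditions: Mn(dpm)3 (5 mol %), PhSiH3, O2 (1 atm), i-PrOH/CH2Cl2, 0 → 23 °C
Reagents that add atoms: dioxygen, O=O
Why: Mukaiyama hydration (metal-hydride hydrogen-atom transfer to the 1,1-disubstituted alkene, trapping of the tertiary radical by O2) gives the Markovnikov tertiary alcohol without touching the ketone or the ketal and creates no stereocentre.

**Step 4**
Reactants: 4 (6R)-6-(2-hydroxypropan-2-yl)-9-methyl-1,4-dioxaspiro[4.5]decan-8-one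
Product: 5 (6R)-9-methyl-6-[2-(triethylsilyloxy)propan-2-yl]-1,4-dioxaspiro[4.5]decan-8-one (C9 epimer mixture)
Conditions: Et3SiOTf, 2,6-lutidine, CH2Cl2, −78 °C
Reagents that add atoms: triethylsilyl triflate, CC[Si](CC)(CC)OS(=O)(=O)C(F)(F)F
Why: Silyl triflate silylation of the tertiary alcohol, needed because a free hydroxyl would protonate the copper enolate of step 9.

**Step 5**
Reactants: 5 (6R)-9-methyl-6-[2-(triethylsilyloxy)propan-2-yl]-1,4-dioxaspiro[4.5]decan-8-one
Product: 6 (6R)-9-methyl-6-[2-(triethylsilyloxy)propan-2-yl]-8-(trimethylsilyloxy)-1,4-dioxaspiro[4.5]dec-8-ene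
Conditions: Me3SiCl, NaI, Et3N, MeCN, 23 °C
Reagents that add atoms: chlorotrimethylsilane, C[Si](C)(C)Cl
Why: Thermodynamic silyl enol ether formation (Me3SiI made in situ, amine base) should favour the tetrasubstituted C8=C9 enol ether, which erases the C9 centre and fixes the bond into which the extra ring carbon is inserted.

**Step 6**
Reactants: 6 (6R)-9-methyl-6-[2-(triethylsilyloxy)propan-2-yl]-8-(trimethylsilyloxy)-1,4-dioxaspiro[4.5]dec-8-ene
Product: 7 siloxycyclopropane from CH2 addition across C8=C9 of 6 (1-methyl-6-(trimethylsilyloxy)bicyclo[4.1.0]heptane core; mixture of cyclopropane-face isomers)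
Conditions: Et2Zn, CH2I2, CH2Cl2, 0 → 23 °C; pyridine quench
Reagents that add atoms: diiodomethane, ICI
Why: Simmons–Smith cyclopropanation with the zinc carbenoid is fastest at the electron-rich silyl enol ether, and the face of addition is irrelevant because both cyclopropane carbons become sp2 or CH2 in step 7.

**Step 7**
Reactants: 7 siloxycyclopropane
Product: 9 (6R)-10-methyl-6-[2-(triethylsilyloxy)propan-2-yl]-1,4-dioxaspiro[4.6]undec-9-en-8-one, via chloro ketone 8 (not isolated)
Conditions: FeCl3 (2.2 equiv), pyridine (1 equiv), DMF, 0 °C; then NaOAc, MeOH, 40 °C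
Reagents that add atoms: none
Why: FeCl3-mediated oxidative ring expansion of a siloxycyclopropane (one-electron oxidation, cleavage of the internal cyclopropane bond to the tertiary β-keto radical, chlorine transfer) followed by E1cB loss of HCl gives the conjugated 3-methylcycloheptenone with the enone position fixed by construction.

**Step 8**
Reactants: 10 ethyltriphenylphosphonium bromide (2 equiv); 11 chloroacetyl chloride
Product: 13 1-chloro-3-(triphenylphosphoranylidene)butan-2-one, via ethylidenetriphenylphosphorane 12 (not isolated)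
Conditions: n-BuLi (2 equiv), THF, −78 → 0 °C; then 11 (1 equiv), −78 → 23 °C
Reagents that add atoms: none
Why: C-acylation of a non-stabilised ylide by an acid chloride with transylidation (the second equivalent of ylide deprotonates the acylphosphonium salt) gives the acyl-stabilised ylide.

**Step 9**
Reactants: 9 (6R)-10-methyl-6-[2-(triethylsilyloxy)propan-2-yl]-1,4-dioxaspiro[4.6]undec-9-en-8-one; 13 1-chloro-3-(triphenylphosphoranylidene)butan-2-one
Product: 17 (1R,7R,10S)-8,8-(ethylenedioxy)-11-(triethylsilyloxy)guai-4-en-3-one, via silyl enol ether 14 (not isolated), via lithium enolate 15 (not isolated), via keto ylide 16 (not isolated)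
Conditions: CuCl (5 mol %), NaOtBu (5 mol %), (S)-p-tol-BINAP (5 mol %), PhMe2SiH, toluene, 0 °C; then MeLi, THF, 0 °C; then 13, Bu4NI (10 mol %), DMPU, −78 → 23 °C; then toluene, 110 °C
Reagents that add atoms: none
Why: Proposed new method: a ligated Cu–H adds hydride to C10 of enone 9 and silane σ-bond metathesis releases silyl enol ether 14, MeLi unmasks the regiodefined lithium enolate 15, this displaces chloride from 13 (C1–C2 bond) to give keto ylide 16, and on heating the ylide carbon C4 adds to the C5 ketone and the oxaphosphetane collapses to the C4=C5 enone and Ph3PO. The closest known reaction types are the one-pot copper-hydride asymmetric conjugate reduction/enolate alkylation of β-substituted cycloalkenones and the enolate alkylation/intramolecular Wittig cyclopentenone annulation with (3-chloro-2-oxopropylidene)triphenylphosphorane; their merger and the α-methyl-branched ylide are untested. Ring A is closed by intramolecular Wittig olefination (five-membered, ylide carbon onto the ring ketone), so the overall event is a reductive (3+2) annulation. C10 is set by the chiral bisphosphine (hydride to the Re face; the distant C7 side chain is not expected to oppose it), and C1 is set by C10, the electrophile entering the enolate anti to the adjacent methyl group (trans-2,3). The step needs 1,4- over 1,2-reduction, C-alkylation at C1 without enolate equilibration to C6, and olefination at C5 only: Cu–H with a hydrosilane is 1,4-selective, the enolate is released from a single silyl enol ether at low temperature, and C5 is the only carbonyl the ylide can reach through a five-membered transition state.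

**Step 10**
Reactants: 17 (1R,7R,10S)-8,8-(ethylenedioxy)-11-(triethylsilyloxy)guai-4-en-3-one
Product: 18 (1R,7R,10S)-11-hydroxyguai-4-ene-3,8-dione
Conditions: 1 M HCl, THF, 0 → 23 °C
Reagents that add atoms: water, O
Why: Mild aqueous acid hydrolyses the dioxolane and the tertiary triethylsilyl ether in one operation, under conditions chosen to be too mild to enolise the new C8 ketone toward C7 or to dehydrate the tertiary β-hydroxy ketone.

**Step 11**
Reactants: 18 (1R,7R,10S)-11-hydroxyguai-4-ene-3,8-dione
Product: 19 (1R,7S,8R,10S)-8,11-dihydroxyguai-4-en-3-one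
Conditions: Et2BOMe, THF/MeOH (4:1), −78 °C; NaBH4; then AcOH, MeOH co-evaporation
Reagents that add atoms: none
Why: Narasaka–Prasad reduction, in which the boron chelate between the C11 hydroxyl and the C8 carbonyl activates only this ketone (the enone should be inert at −78 °C) and exposes the carbonyl face on the side of C7–H, so that external hydride should give the 8R alcohol cis to the C7 side chain and to the C10 methyl group.

**Step 12**
Reactants: 19 (1R,7S,8R,10S)-8,11-dihydroxyguai-4-en-3-one
Product: 20 (1R,7S,8R,10S)-11-hydroxy-8-(methacryloyloxy)guai-4-en-3-one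
Conditions: methacrylic anhydride, Et3N, DMAP (10 mol %), CH2Cl2, 0 → 23 °C
Reagents that add atoms: methacrylic anhydride, CC(=C)C(=O)OC(=O)C(C)=C
Why: DMAP-catalysed acylation is expected to take the secondary C8 hydroxyl well before the tertiary C11 hydroxyl.

**Step 13**
Reactants: 20 (1R,7S,8R,10S)-11-hydroxy-8-(methacryloyloxy)guai-4-en-3-one
Product: 21 (1R,7S,8R,10S)-11-acetoxy-8-(methacryloyloxy)guai-4-en-3-one (target)
Conditions: Ac2O, DMAP (1 equiv), Et3N, CH2Cl2, 40 °C
Reagents that add atoms: acetic anhydride, CC(=O)OC(C)=O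
Why: Steglich-type DMAP acetylation of the tertiary alcohol under basic conditions avoids ionisation of the tertiary centre and leaves the methacrylate and the enone untouched.

**Compound list**
1 | 1,4-dioxaspiro[4.5]dec-6-en-8-one | O=C1CCC2(OCCO2)C=C1 | starting material
2 | (±)-9-methyl-1,4-dioxaspiro[4.5]dec-6-en-8-one | CC1CC2(OCCO2)C=CC1=O | intermediate
3 | (6R)-9-methyl-6-(prop-1-en-2-yl)-1,4-dioxaspiro[4.5]decan-8-one (C9 epimers) | O1CCOC12CC(C)C(=O)C[C@@H]2C(C)=C | intermediate
4 | (6R)-6-(2-hydroxypropan-2-yl)-9-methyl-1,4-dioxaspiro[4.5]decan-8-one (C9 epimers) | O1CCOC12CC(C)C(=O)C[C@@H]2C(C)(C)O | intermediate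
5 | (6R)-9-methyl-6-[2-(triethylsilyloxy)propan-2-yl]-1,4-dioxaspiro[4.5]decan-8-one (C9 epimers) | O1CCOC12CC(C)C(=O)C[C@@H]2C(C)(C)O[Si](CC)(CC)CC | intermediate
6 | (6R)-9-methyl-6-[2-(triethylsilyloxy)propan-2-yl]-8-(trimethylsilyloxy)-1,4-dioxaspiro[4.5]dec-8-ene | O1CCOC12CC(C)=C(O[Si](C)(C)C)C[C@@H]2C(C)(C)O[Si](CC)(CC)CC | intermediate
7 | siloxycyclopropane (CH2 across C8=C9 of 6; cyclopropane-face isomers) | O1CCOC12CC3(C)CC3(O[Si](C)(C)C)C[C@@H]2C(C)(C)O[Si](CC)(CC)CC | intermediate
8 | (6R)-10-chloro-10-methyl-6-[2-(triethylsilyloxy)propan-2-yl]-1,4-dioxaspiro[4.6]undecan-8-one | O1CCOC12CC(C)(Cl)CC(=O)C[C@@H]2C(C)(C)O[Si](CC)(CC)CC | intermediate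
9 | (6R)-10-methyl-6-[2-(triethylsilyloxy)propan-2-yl]-1,4-dioxaspiro[4.6]undec-9-en-8-one | O1CCOC12CC(C)=CC(=O)C[C@@H]2C(C)(C)O[Si](CC)(CC)CC | intermediate
10 | ethyltriphenylphosphonium bromide | CC[P+](c1ccccc1)(c1ccccc1)c1ccccc1.[Br-] | starting material
11 | chloroacetyl chloride | ClCC(Cl)=O | starting material
12 | ethylidenetriphenylphosphorane | CC=P(c1ccccc1)(c1ccccc1)c1ccccc1 | intermediate
13 | 1-chloro-3-(triphenylphosphoranylidene)butan-2-one | CC(C(=O)CCl)=P(c1ccccc1)(c1ccccc1)c1ccccc1 | intermediate
14 | (6R,10S)-8-[dimethyl(phenyl)silyloxy]-10-methyl-6-[2-(triethylsilyloxy)propan-2-yl]-1,4-dioxaspiro[4.6]undec-8-ene | O1CCOC13C[C@H](C)C=C(O[Si](C)(C)c2ccccc2)C[C@@H]3C(C)(C)O[Si](CC)(CC)CC | intermediate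
15 | lithium (6R,10S)-10-methyl-6-[2-(triethylsilyloxy)propan-2-yl]-1,4-dioxaspiro[4.6]undec-8-en-8-olate | O1CCOC13C[C@H](C)C=C(O[Li])C[C@@H]3C(C)(C)O[Si](CC)(CC)CC | intermediate
16 | (6R,9R,10S)-10-methyl-9-[2-oxo-3-(triphenylphosphoranylidene)butyl]-6-[2-(triethylsilyloxy)propan-2-yl]-1,4-dioxaspiro[4.6]undecan-8-one | O1CCOC13C[C@H](C)[C@@H](CC(=O)C(C)=P(c2ccccc2)(c2ccccc2)c2ccccc2)C(=O)C[C@@H]3C(C)(C)O[Si](CC)(CC)CC | intermediate
17 | (1R,7R,10S)-8,8-(ethylenedioxy)-11-(triethylsilyloxy)guai-4-en-3-one | O1CCOC13C[C@H](C)[C@H]2CC(=O)C(C)=C2C[C@@H]3C(C)(C)O[Si](CC)(CC)CC | intermediate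
18 | (1R,7R,10S)-11-hydroxyguai-4-ene-3,8-dione | O=C1C[C@H](C)[C@H]2CC(=O)C(C)=C2C[C@@H]1C(C)(C)O | intermediate
19 | (1R,7S,8R,10S)-8,11-dihydroxyguai-4-en-3-one | O[C@@H]1C[C@H](C)[C@H]2CC(=O)C(C)=C2C[C@@H]1C(C)(C)O | intermediate
20 | (1R,7S,8R,10S)-11-hydroxy-8-(methacryloyloxy)guai-4-en-3-one | C=C(C)C(=O)O[C@@H]1C[C@H](C)[C@H]2CC(=O)C(C)=C2C[C@@H]1C(C)(C)O | intermediate
21 | (1R,7S,8R,10S)-11-acetoxy-8-(methacryloyloxy)guai-4-en-3-one | C=C(C)C(=O)O[C@@H]1C[C@H](C)[C@H]2CC(=O)C(C)=C2C[C@@H]1C(C)(C)OC(C)=O | target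

**Step count**
Total: 13 steps. Longest linear sequence: 12 steps (steps 1–7 and 9–13); step 8 is a one-step side branch.

**Steps most likely to fail**

Step 9 (proposed new method). The enolate may take a proton from the chloromethyl ketone unit of 13 instead of displacing chloride, or the α-branched stabilised ylide may fail to olefinate the hindered ring ketone. The fallback uses known chemistry and sets out from 9. The same copper-hydride reduction and MeLi cleavage give enolate 15, which is alkylated with 1-bromobut-2-yne to (6R,9R,10S)-9-(but-2-yn-1-yl)-10-methyl-6-[2-(triethylsilyloxy)propan-2-yl]-1,4-dioxaspiro[4.6]undecan-8-one F1. Carbonyl-assisted hydration of the alkyne (NaAuCl4 cat., aqueous MeOH, 23 °C) gives the 1,4-diketone (6R,9R,10S)-10-methyl-9-(2-oxobutyl)-6-[2-(triethylsilyloxy)propan-2-yl]-1,4-dioxaspiro[4.6]undecan-8-one F2. Aldol condensation (KOH, EtOH, 60 °C) then closes ring A and comes back to the route at 17.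

Step 7. Lewis-acidic FeCl3 may open the dioxolane or the silyl ether, and the basic second stage may trigger β-elimination of a ketal oxygen through the dienolate of 9. The fallback sets out from 6. Dibromocarbene addition (CHBr3, KOtBu, pentane, −20 °C) gives the dibromocyclopropane F3. This opens thermally (toluene, pyridine, 110 °C; cyclopropyl-to-allyl cation electrocyclic opening with loss of bromotrimethylsilane) to (6R)-9-bromo-10-methyl-6-[2-(triethylsilyloxy)propan-2-yl]-1,4-dioxaspiro[4.6]undec-9-en-8-one F4. Hydrodebromination (Bu3SnH, Pd(PPh3)4, THF) comes back to the route at 9.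

Step 11. Facial selectivity of hydride delivery to the C8 ketone may be poor, or the enone may be reduced as well. The fallback sets out from 18. L-Selectride (excess, THF, −78 °C) reduces the C8 ketone under steric approach control (anti to the C7 side chain) and the enone carbonyl in the 1,2 sense, giving (1R,7S,8R,10S)-guai-4-ene-3,8,11-triol F5 (C3 epimers). MnO2 (CH2Cl2, 23 °C) re-oxidises only the allylic C3 alcohol and comes back to the route at 19.

**Further compounds**
F1 | step 9 | (6R,9R,10S)-9-(but-2-yn-1-yl)-10-methyl-6-[2-(triethylsilyloxy)propan-2-yl]-1,4-dioxaspiro[4.6]undecan-8-one | O1CCOC13C[C@H](C)[C@@H](CC#CC)C(=O)C[C@@H]3C(C)(C)O[Si](CC)(CC)CC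
F2 | step 9 | (6R,9R,10S)-10-methyl-9-(2-oxobutyl)-6-[2-(triethylsilyloxy)propan-2-yl]-1,4-dioxaspiro[4.6]undecan-8-one | O1CCOC13C[C@H](C)[C@@H](CC(=O)CC)C(=O)C[C@@H]3C(C)(C)O[Si](CC)(CC)CC
F3 | step 7 | dibromocyclopropane from CBr2 addition across C8=C9 of 6 (cyclopropane-face isomers) | O1CCOC12CC3(C)C(Br)(Br)C3(O[Si](C)(C)C)C[C@@H]2C(C)(C)O[Si](CC)(CC)CC
F4 | step 7 | (6R)-9-bromo-10-methyl-6-[2-(triethylsilyloxy)propan-2-yl]-1,4-dioxaspiro[4.6]undec-9-en-8-one | O1CCOC12CC(C)=C(Br)C(=O)C[C@@H]2C(C)(C)O[Si](CC)(CC)CC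
F5 | step 11 | (1R,7S,8R,10S)-guai-4-ene-3,8,11-triol (C3 epimers) | O[C@@H]1C[C@H](C)[C@H]2CC(O)C(C)=C2C[C@@H]1C(C)(C)O
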